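**Retrosynthetic overview**
1. Target ⇐ two SN2 O-demethylations of a bicyclic methyl enol ether that carries a 3-methoxybenzoyl group.
2. Bicyclo[3.3.1]nonane ⇐ 1,3 O→C shift: the C8–C1 bond between two quaternary carbons is made last, by moving the tertiary pyran carbon of a 4a-geranyl-4aH-chromen-5-one from the enol-ether oxygen to the adjacent ring carbon.
3. That dienone ⇐ dearomatizing ortho-C-geranylation of a hexasubstituted 5-hydroxychroman; the pyran ring relays the lavandulol-derived centre (later C7) to the new quaternary carbon (later C5).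
4. Chroman ⇐ C8 prenylation, and before that acid closure of the pyran ring from a C-lavandulyl resorcinol ketone made with (R)-lavandulol.
5. Resorcinol ketone ⇐ Friedel–Crafts aroylation of 5-methoxyresorcinol. Ring order: benzene ring (bought), then pyran, then dearomatization, then the carbocyclic bridge.

Assumption: (R)-lavandulol is taken as a commercial enantiopure starting material, and the target is one enol tautomer of a rapidly equilibrating enolised β-diketone.

**Step 1**
Reactants: 1 5-methoxybenzene-1,3-diol; 2 3-methoxybenzoyl chloride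
Product: 3 (2,4-dihydroxy-6-methoxyphenyl)(3-methoxyphenyl)methanone
Conditions: AlCl3 (2.2 equiv), PhNO2/CH2Cl2, 0 → 25 °C; aq. HCl work-up
Reagents that add atoms: none
Why: Friedel–Crafts acylation, in which the acylium ion attacks C4 (para to one OH, ortho to OMe) in preference to the doubly flanked C2; the minor 2,6-dihydroxy isomer is removed by crystallisation and no stereocentre is formed.

**Step 2**
Reactants: 4 (2R)-5-methyl-2-(prop-1-en-2-yl)hex-4-en-1-ol [(R)-lavandulol]
Product: 5 (2R)-5-methyl-2-(prop-1-en-2-yl)hex-4-en-1-yl trifluoromethanesulfonate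
Conditions: Tf2O, 2,6-lutidine, CH2Cl2, −78 °C; used cold without purification
Reagents that add atoms: trifluoromethanesulfonic anhydride, O=S(=O)(OS(=O)(=O)C(F)(F)F)C(F)(F)F
Why: O-sulfonylation of a primary alcohol, which does not touch the stereocentre that later becomes C7 of the target.

**Step 3**
Reactants: 3 (2,4-dihydroxy-6-methoxyphenyl)(3-methoxyphenyl)methanone; 5 (2R)-5-methyl-2-(prop-1-en-2-yl)hex-4-en-1-yl trifluoromethanesulfonate
Product: 7 [(3S)-5-hydroxy-7-methoxy-2,2-dimethyl-3-(3-methylbut-2-en-1-yl)-3,4-dihydro-2H-chromen-6-yl](3-methoxyphenyl)methanone, via C-lavandulyl resorcinol ketone 6 (not isolated)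
Conditions: LiN(SiMe3)2 (2.1 equiv), THF, −78 °C; 5, −78 → 0 °C; aq. HCl work-up; crude, Amberlyst-15 (cat.), CH2Cl2, 25 °C
Reagents that add atoms: none
Why: SN2 C-alkylation of the dilithium dianion at C3 (the carbon between the two oxido groups, with tight O–Li pairing holding back O-alkylation), then acid-catalysed Markovnikov hydroalkoxylation of the isopropenyl group by the free, non-chelated 4-OH to close the 2,2-dimethylpyran; the stereocentre is carried over unchanged from 4 (its descriptor becomes S only through CIP priorities).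

**Step 4**
Reactants: 7 [(3S)-5-hydroxy-7-methoxy-2,2-dimethyl-3-(3-methylbut-2-en-1-yl)-3,4-dihydro-2H-chromen-6-yl](3-methoxyphenyl)methanone; 8 2-methylbut-3-en-2-ol
Product: 9 [(3S)-5-hydroxy-7-methoxy-2,2-dimethyl-3,8-bis(3-methylbut-2-en-1-yl)-3,4-dihydro-2H-chromen-6-yl](3-methoxyphenyl)methanone
Conditions: Sc(OTf)3 (10 mol%), CH2Cl2, 0 → 25 °C
Reagents that add atoms: none
Why: Friedel–Crafts allylation, in which the dimethylallyl cation is captured at its primary terminus by C8, the only free ring carbon (flanked by OMe and the pyran oxygen, para to OH); no OH sits next to the new prenyl group, so no second pyran can close, and no stereocentre is formed.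

**Step 5**
Reactants: 9 [(3S)-5-hydroxy-7-methoxy-2,2-dimethyl-3,8-bis(3-methylbut-2-en-1-yl)-3,4-dihydro-2H-chromen-6-yl](3-methoxyphenyl)methanone; 10 (2E)-1-bromo-3,7-dimethylocta-2,6-diene (geranyl bromide)
Product: 11 (3S,4aR)-4a-[(2E)-3,7-dimethylocta-2,6-dien-1-yl]-7-methoxy-6-(3-methoxybenzoyl)-2,2-dimethyl-3,8-bis(3-methylbut-2-en-1-yl)-3,4-dihydro-2H-chromen-5(4aH)-one
Conditions: NaH (1.1 equiv), toluene, 0 → 40 °C
Reagents that add atoms: none
Why: Alkylative dearomatization by ortho-C-allylation (SN2 at the primary carbon, so E geometry is kept) of a 2,6-disubstituted sodium phenoxide in a non-polar solvent, where the oxygen-bound sodium delivers the bromide to C4a (the other ortho carbon bears the aroyl group and the para carbon C8 is shielded by OMe, prenyl and the pyran gem-dimethyl side); geranyl is expected to enter along the axial trajectory of the half-chair pyran, anti to the C3 prenyl group, which sets the quaternary centre 4aR.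

**Step 6**
Reactants: 11 (3S,4aR)-4a-[(2E)-3,7-dimethylocta-2,6-dien-1-yl]-7-methoxy-6-(3-methoxybenzoyl)-2,2-dimethyl-3,8-bis(3-methylbut-2-en-1-yl)-3,4-dihydro-2H-chromen-5(4aH)-one
Product: 12 (1R,5R,7S)-1-[(2E)-3,7-dimethylocta-2,6-dien-1-yl]-4-methoxy-3-(3-methoxybenzoyl)-6,6-dimethyl-5,7-bis(3-methylbut-2-en-1-yl)bicyclo[3.3.1]non-3-ene-2,9-dione
Conditions: Me3SiOTf (20 mol%), 2,6-di-tert-butyl-4-methylpyridine (30 mol%), CH2Cl2, −78 → −20 °C
Reagents that add atoms: none
Why: Proposed new method: O-silylation of the C5 carbonyl makes the cross-conjugated dienone an oxocarbenium ion whose tertiary C2–O1 bond ionises, leaving a silyl dienol ether tethered to a tertiary cation that is born next to C8 and collapses there (closest known types: Lewis-acid 1,3 O-to-C rearrangement of alkyl enol ethers and vinylogous Mukaiyama tert-alkylation); the hindered pyridine stops proton-mediated olefin isomerisation, and because the tether can only bridge C4a and C8 on the face it already occupies, both bridgeheads follow from the C4a and C3 centres and the C7 prenyl group ends up endo (syn to the oxygenated three-carbon bridge).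

**Step 7**
Reactants: 12 (1R,5R,7S)-1-[(2E)-3,7-dimethylocta-2,6-dien-1-yl]-4-methoxy-3-(3-methoxybenzoyl)-6,6-dimethyl-5,7-bis(3-methylbut-2-en-1-yl)bicyclo[3.3.1]non-3-ene-2,9-dione
Product: 14 (1S,5S,7S)-5-[(2E)-3,7-dimethylocta-2,6-dien-1-yl]-4-hydroxy-3-(3-hydroxybenzoyl)-8,8-dimethyl-1,7-bis(3-methylbut-2-en-1-yl)bicyclo[3.3.1]non-3-ene-2,9-dione, via 3'-O-methyl trione 13 (not isolated)
Conditions: NaSEt (6 equiv), DMF, 120 °C; then aq. HCl
Reagents that add atoms: none
Why: SN2 O-demethylation by thiolate, first at the vinylogous methyl ester (the resulting trione enolate is inert to further attack) and then at the aryl methyl ether; the isolated olefins and the three stereocentres are untouched, and the descriptors change only because the carbonyl and enol positions are renumbered.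

**Compound list**
1 | 5-methoxybenzene-1,3-diol | COc1cc(O)cc(O)c1 | starting material
2 | 3-methoxybenzoyl chloride | COc1cccc(c1)C(Cl)=O | starting material
3 | (2,4-dihydroxy-6-methoxyphenyl)(3-methoxyphenyl)methanone | COc1cccc(c1)C(=O)c1c(O)cc(O)cc1OC | intermediate
4 | (2R)-5-methyl-2-(prop-1-en-2-yl)hex-4-en-1-ol | CC(C)=CC[C@@H](CO)C(C)=C | starting material
5 | (2R)-5-methyl-2-(prop-1-en-2-yl)hex-4-en-1-yl trifluoromethanesulfonate | CC(C)=CC[C@@H](COS(=O)(=O)C(F)(F)F)C(C)=C | intermediate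
6 | {2,4-dihydroxy-6-methoxy-3-[(2S)-5-methyl-2-(prop-1-en-2-yl)hex-4-en-1-yl]phenyl}(3-methoxyphenyl)methanone | COc1cccc(c1)C(=O)c1c(OC)cc(O)c(C[C@H](CC=C(C)C)C(C)=C)c1O | intermediate
7 | [(3S)-5-hydroxy-7-methoxy-2,2-dimethyl-3-(3-methylbut-2-en-1-yl)-3,4-dihydro-2H-chromen-6-yl](3-methoxyphenyl)methanone | COc1cccc(c1)C(=O)c1c(OC)cc2OC(C)(C)[C@@H](CC=C(C)C)Cc2c1O | intermediate
8 | 2-methylbut-3-en-2-ol | CC(C)(O)C=C | starting material
9 | [(3S)-5-hydroxy-7-methoxy-2,2-dimethyl-3,8-bis(3-methylbut-2-en-1-yl)-3,4-dihydro-2H-chromen-6-yl](3-methoxyphenyl)methanone | COc1cccc(c1)C(=O)c1c(OC)c(CC=C(C)C)c2OC(C)(C)[C@@H](CC=C(C)C)Cc2c1O | intermediate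
10 | (2E)-1-bromo-3,7-dimethylocta-2,6-diene | CC(C)=CCC/C(C)=C/CBr | starting material
11 | (3S,4aR)-4a-[(2E)-3,7-dimethylocta-2,6-dien-1-yl]-7-methoxy-6-(3-methoxybenzoyl)-2,2-dimethyl-3,8-bis(3-methylbut-2-en-1-yl)-3,4-dihydro-2H-chromen-5(4aH)-one | CC(C)=CCC/C(C)=C/C[C@@]12C[C@H](CC=C(C)C)C(C)(C)OC1=C(CC=C(C)C)C(OC)=C(C(=O)c1cccc(OC)c1)C2=O | intermediate
12 | (1R,5R,7S)-1-[(2E)-3,7-dimethylocta-2,6-dien-1-yl]-4-methoxy-3-(3-methoxybenzoyl)-6,6-dimethyl-5,7-bis(3-methylbut-2-en-1-yl)bicyclo[3.3.1]non-3-ene-2,9-dione | CC(C)=CCC/C(C)=C/C[C@]12C[C@H](CC=C(C)C)C(C)(C)[C@](CC=C(C)C)(C(OC)=C(C(=O)c3cccc(OC)c3)C1=O)C2=O | intermediate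
13 | (1S,5S,7S)-5-[(2E)-3,7-dimethylocta-2,6-dien-1-yl]-4-hydroxy-3-(3-methoxybenzoyl)-8,8-dimethyl-1,7-bis(3-methylbut-2-en-1-yl)bicyclo[3.3.1]non-3-ene-2,9-dione | CC(C)=CCC/C(C)=C/C[C@]12C[C@H](CC=C(C)C)C(C)(C)[C@](CC=C(C)C)(C(=O)C(C(=O)c3cccc(OC)c3)=C1O)C2=O | intermediate
14 | (1S,5S,7S)-5-[(2E)-3,7-dimethylocta-2,6-dien-1-yl]-4-hydroxy-3-(3-hydroxybenzoyl)-8,8-dimethyl-1,7-bis(3-methylbut-2-en-1-yl)bicyclo[3.3.1]non-3-ene-2,9-dione | CC(C)=CCC/C(C)=C/C[C@]12C[C@H](CC=C(C)C)C(C)(C)[C@](CC=C(C)C)(C(=O)C(C(=O)c3cccc(O)c3)=C1O)C2=O | target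

**Step count and risks**
Total steps: 7. Longest linear sequence: 6 (steps 1, 3, 4, 5, 6, 7 from compound 1; equally steps 2 to 7 from compound 4).

The three steps most likely to fail, most risky first:

Step 6 (the O-to-C shift is unprecedented in this setting; the ion pair may re-close at oxygen or lose a proton). The fallback sets out from 11 and comes back at 13. It moves the ring closure to the free enol under protic conditions: cleave the vinylogous methyl ether of 11 with LiCl in DMSO at 100 °C to give (3S,4aR)-4a-[(2E)-3,7-dimethylocta-2,6-dien-1-yl]-7-hydroxy-6-(3-methoxybenzoyl)-2,2-dimethyl-3,8-bis(3-methylbut-2-en-1-yl)-3,4-dihydro-2H-chromen-5(4aH)-one F6, then ionise the pyran in formic acid at 40 °C so that the tertiary cation is trapped by the enol carbon, giving 13, which step 7 converts to 14.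

Step 5 (O-alkylation or attack at the para carbon C8 may compete, and the facial selectivity is a prediction). The fallback sets out from 7 and comes back at 11. It blocks C8 before dearomatization: brominate 7 with N-bromosuccinimide in CH2Cl2 at −40 °C to give [(3S)-8-bromo-5-hydroxy-7-methoxy-2,2-dimethyl-3-(3-methylbut-2-en-1-yl)-3,4-dihydro-2H-chromen-6-yl](3-methoxyphenyl)methanone F4, geranylate it with NaH and 10 in toluene, where only C4a remains as a carbon nucleophile, to give (3S,4aR)-8-bromo-4a-[(2E)-3,7-dimethylocta-2,6-dien-1-yl]-7-methoxy-6-(3-methoxybenzoyl)-2,2-dimethyl-3-(3-methylbut-2-en-1-yl)-3,4-dihydro-2H-chromen-5(4aH)-one F5, and replace the vinylic bromide by prenyl in a Stille coupling with tributyl(3-methylbut-2-en-1-yl)stannane (Pd2(dba)3, AsPh3, DMF, 60 °C) to reach 11.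

Step 3 (the unactivated primary triflate may alkylate the 4-oxygen instead of C3). The fallback sets out from 3 and 4 and comes back at 7. It makes the aryl–CH2 bond by cross-coupling: iodinate 3 between the two hydroxyl groups (N-iodosuccinimide, MeCN, 0 °C) to give (2,4-dihydroxy-3-iodo-6-methoxyphenyl)(3-methoxyphenyl)methanone F1; convert 4 (I2, PPh3, imidazole) into (2R)-1-iodo-5-methyl-2-(prop-1-en-2-yl)hex-4-ene F2; exchange iodine for lithium (t-BuLi, Et2O, −78 °C) and trap with 9-methoxy-9-borabicyclo[3.3.1]nonane to give lithium 9-methoxy-9-[(2R)-5-methyl-2-(prop-1-en-2-yl)hex-4-en-1-yl]-9-boranuidabicyclo[3.3.1]nonane F3; B-alkyl Suzuki–Miyaura coupling of F3 with F1 (PdCl2(dppf), K3PO4, DMF/H2O, 60 °C) gives 6, which Amberlyst-15 closes to 7 as in step 3.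

**Further compounds**
F1 | step 3 | (2,4-dihydroxy-3-iodo-6-methoxyphenyl)(3-methoxyphenyl)methanone | COc1cccc(c1)C(=O)c1c(OC)cc(O)c(I)c1O
F2 | step 3 | (2R)-1-iodo-5-methyl-2-(prop-1-en-2-yl)hex-4-ene | CC(C)=CC[C@@H](CI)C(C)=C
F3 | step 3 | lithium 9-methoxy-9-[(2R)-5-methyl-2-(prop-1-en-2-yl)hex-4-en-1-yl]-9-boranuidabicyclo[3.3.1]nonane | [Li+].CO[B-]1(C[C@H](CC=C(C)C)C(C)=C)C2CCCC1CCC2
F4 | step 5 | [(3S)-8-bromo-5-hydroxy-7-methoxy-2,2-dimethyl-3-(3-methylbut-2-en-1-yl)-3,4-dihydro-2H-chromen-6-yl](3-methoxyphenyl)methanone | COc1cccc(c1)C(=O)c1c(OC)c(Br)c2OC(C)(C)[C@@H](CC=C(C)C)Cc2c1O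
F5 | step 5 | (3S,4aR)-8-bromo-4a-[(2E)-3,7-dimethylocta-2,6-dien-1-yl]-7-methoxy-6-(3-methoxybenzoyl)-2,2-dimethyl-3-(3-methylbut-2-en-1-yl)-3,4-dihydro-2H-chromen-5(4aH)-one | CC(C)=CCC/C(C)=C/C[C@@]12C[C@H](CC=C(C)C)C(C)(C)OC1=C(Br)C(OC)=C(C(=O)c1cccc(OC)c1)C2=O
F6 | step 6 | (3S,4aR)-4a-[(2E)-3,7-dimethylocta-2,6-dien-1-yl]-7-hydroxy-6-(3-methoxybenzoyl)-2,2-dimethyl-3,8-bis(3-methylbut-2-en-1-yl)-3,4-dihydro-2H-chromen-5(4aH)-one | CC(C)=CCC/C(C)=C/C[C@@]12C[C@H](CC=C(C)C)C(C)(C)OC1=C(CC=C(C)C)C(O)=C(C(=O)c1cccc(OC)c1)C2=O
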